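The angular methyl C20 is stored as a cyclopropane. In labdane numbering, quaternary C10 (shared by ring A and ring B) carries C20 next to C9, the carbon alpha to the C8 carbonyl that later becomes the exocyclic methylene, so C9–C10–C20 can be a three-membered ring fused to ring B. One copper-carbene addition of a C9 diazoketone to the exocyclic C10=C20 alkene of a preformed, enantioenriched ring A (C4 and C5 already set) closes ring B and the cyclopropane and fixes C10. Reductive opening of the C9–C20 bond then releases the methyl and a regiodefined C8 enolate, to which the side chain is attached at C9.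

Key step: step 8

Assumption: the SMILES is read literally, so H5, C20 and the C19 ester lie on one face (a cis-fused, 5-epi labdane) and the epoxide is 13R,14R; labdane numbering is used for atoms throughout.

Step 1
Reactants: 1 3-methylcyclohex-2-en-1-one; 2 ethynyltrimethylsilane
Product: 4 trimethyl({(3S)-3-methyl-3-[1-(trimethylsilyl)ethenyl]cyclohex-1-en-1-yl}oxy)silane, via aluminium enolate 3 (not isolated)
Conditions: 2, i-Bu2AlH, hexanes, 55 °C; then 1, Cu(OTf)2 (5 mol%), chiral sulfonate-bearing imidazolinium salt (N-heterocyclic carbene precursor, 5 mol%, enantiomer giving the 3S centre), THF, −78 → −15 °C; then Me3SiOTf, −78 → 0 °C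
Reagents that add atoms: [1-(trimethylsilyl)ethenyl]bis(2-methylpropyl)alumane, made in the flask from 2 (C=C([Si](C)(C)C)[Al](CC(C)C)CC(C)C); trimethylsilyl triflate (C[Si](C)(C)OS(=O)(=O)C(F)(F)F)
Why: Copper-catalysed asymmetric conjugate addition of a silyl-substituted vinylaluminium reagent to a β-substituted cyclic enone is an established way to vinyl-bearing quaternary centres; the chiral carbene–copper complex selects the enone face and so sets C4, and O-silylation of the aluminium enolate fixes the enolate regiochemistry toward C5.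

Step 2
Reactants: 4 trimethyl({(3S)-3-methyl-3-[1-(trimethylsilyl)ethenyl]cyclohex-1-en-1-yl}oxy)silane; 5 methyl acrylate
Product: 7 methyl 3-{(1R,2S)-2-methyl-6-oxo-2-[1-(trimethylsilyl)ethenyl]cyclohexyl}propanoate, via lithium enolate 6 (not isolated)
Conditions: MeLi, THF, 0 °C → rt; then 5 (1.05 equiv, slow addition), −78 °C; AcOH quench at −78 °C
Reagents that add atoms: methyl acrylate 5 (C=CC(=O)OC)
Why: Methyllithium cleaves the enol silane to the regiodefined lithium enolate, which undergoes Michael addition to the acrylate at C5 on the face opposite the bulky 1-silylvinyl group of the neighbouring quaternary carbon, so the propanoate chain should end trans to that group and cis to the methyl, and the cold acidic quench keeps this kinetic configuration.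

Step 3
Reactants: 7 methyl 3-{(1R,2S)-2-methyl-6-oxo-2-[1-(trimethylsilyl)ethenyl]cyclohexyl}propanoate
Product: 8 methyl 3-[(1R,2R)-2-ethenyl-2-methyl-6-oxocyclohexyl]propanoate
Conditions: CF3CO2H (5 equiv), CH2Cl2, 0 °C → rt
Reagents that add atoms: none
Why: Protodesilylation of a vinylsilane by a protic acid (ipso protonation, then loss of silicon from the β-silyl cation) unmasks the plain vinyl group, while ketone, ester and both stereocentres are untouched under these mild conditions (the descriptor at C4 changes only through the priority rules).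

Step 4
Reactants: 8 methyl 3-[(1R,2R)-2-ethenyl-2-methyl-6-oxocyclohexyl]propanoate
Product: 9 methyl (1S,2R)-2-(3-methoxy-3-oxopropyl)-1-methyl-3-oxocyclohexane-1-carboxylate
Conditions: O3, NaOH (2.5 M in MeOH), CH2Cl2, −78 °C
Reagents that add atoms: ozone ([O-][O+]=O); methanol (CO)
Why: Ozonolysis in methanolic NaOH converts a terminal alkene directly into the methyl ester (the aldehyde hemiacetal is oxidised by ozone), which gives the C19 ester at a temperature where the epimerisable C5 centre is not enolised.

Step 5
Reactants: 9 methyl (1S,2R)-2-(3-methoxy-3-oxopropyl)-1-methyl-3-oxocyclohexane-1-carboxylate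
Product: 10 methyl (1S,2S)-2-(3-methoxy-3-oxopropyl)-1-methyl-3-methylidenecyclohexane-1-carboxylate
Conditions: Zn, CH2Br2, TiCl4, THF/CH2Cl2, 0 °C → rt
Reagents that add atoms: dibromomethane (BrCBr)
Why: The non-basic Zn/CH2Br2/TiCl4 methylenation converts the hindered ketone into the exocyclic C10=C20 alkene without touching the esters or enolising C5, whose configuration is thereby locked.

Step 6
Reactants: 10 methyl (1S,2S)-2-(3-methoxy-3-oxopropyl)-1-methyl-3-methylidenecyclohexane-1-carboxylate
Product: 11 3-[(1S,2S)-2-(methoxycarbonyl)-2-methyl-6-methylidenecyclohexyl]propanoic acid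
Conditions: LiOH·H2O (1.5 equiv), THF/MeOH/H2O, 0 °C → rt; then 1 M HCl to pH 3, 0 °C
Reagents that add atoms: lithium hydroxide ([Li+].[OH-])
Why: Saponification discriminates on steric grounds, since the unhindered chain ester is hydrolysed while the methyl ester on quaternary C4 is inert under these conditions.

Step 7
Reactants: 11 3-[(1S,2S)-2-(methoxycarbonyl)-2-methyl-6-methylidenecyclohexyl]propanoic acid; 12 (trimethylsilyl)diazomethane
Product: 14 methyl (1S,2S)-2-(4-diazo-3-oxobutyl)-1-methyl-3-methylidenecyclohexane-1-carboxylate, via mixed anhydride 13 (not isolated)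
Conditions: ClCO2Et, Et3N, THF, −15 °C; then 12 (2 equiv), MeCN, 0 °C → rt
Reagents that add atoms: (trimethylsilyl)diazomethane 12 (C[Si](C)(C)C=[N+]=[N-])
Why: Acylation of (trimethylsilyl)diazomethane by a mixed carbonic anhydride (Arndt–Eistert-type diazoketone synthesis) installs C9 without generating HCl, which would threaten the acid-sensitive exocyclic alkene.

Step 8
Reactants: 14 methyl (1S,2S)-2-(4-diazo-3-oxobutyl)-1-methyl-3-methylidenecyclohexane-1-carboxylate
Product: 15 methyl (1R,3R,7S,8S)-8-methyl-4-oxotricyclo[5.4.0.0(1,3)]undecane-8-carboxylate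
Conditions: Cu(acac)2 (5 mol%), toluene, 110 °C, slow addition of 14 at high dilution
Reagents that add atoms: none
Why: Cu(acac)2 is reduced in the flask to the active monovalent copper species, which decomposes the diazoketone with loss of N2 to an electrophilic copper carbenoid at C9 that adds in a concerted, asynchronous [2+1] fashion to the C10=C20 alkene. The closest known reaction type is the copper-catalysed intramolecular cyclopropanation of δ,ε-unsaturated diazomethyl ketones to bicyclo[4.1.0]heptan-2-ones. Ring B closes in the 6-exo mode by bonding of C9 to the internal alkene carbon C10 (the π bond stays outside the new ring), and the cyclopropane closes in the same event through the C9–C20 bond. C10 is controlled by C5 through the three-atom tether: in the favoured chair the C5 side chain is axial (no allylic 1,3-strain with the methylene, anti to the axial C4 ester, C4 methyl equatorial), so the carbenoid should reach only the alkene face on the side of C6, which places C9 cis to C6 and C20 cis to H5; C9 follows from C10 because a cyclopropane on a six-membered ring must be cis-fused. The step needs π-addition to win over insertion into the tertiary allylic C5–H bond and over addition to the other face through the equatorial rotamer; the copper carbenoid's known preference for alkenes over C–H bonds and the axial tether are what should secure this.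

Step 9
Reactants: 15 methyl (1R,3R,7S,8S)-8-methyl-4-oxotricyclo[5.4.0.0(1,3)]undecane-8-carboxylate; 16 allyl bromide
Product: 18 methyl (1S,4aS,5R,8aS)-1,4a-dimethyl-6-oxo-5-(prop-2-en-1-yl)decahydronaphthalene-1-carboxylate, via lithium enolate 17 (not isolated)
Conditions: Li (2.2 equiv), t-BuOH (1.0 equiv), NH3(l)/THF, −78 °C; then 16 (excess), −78 → −33 °C; NH4Cl
Reagents that add atoms: allyl bromide 16 (C=CCBr)
Why: Dissolving-metal reduction of the cyclopropyl ketone cleaves the C9–C20 bond, the one aligned with the carbonyl π system, to give the C20 methyl and the regiodefined C8 lithium enolate (reductive alkylation), and allyl bromide should then attack C9 on the convex face of the cis-fused bicycle, anti to the ring A methylene C1 that is axial on ring B, so that the allyl group ends cis to C20; the hindered C4 ester is expected to survive a stoichiometric amount of lithium at −78 °C.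

Step 10
Reactants: 18 methyl (1S,4aS,5R,8aS)-1,4a-dimethyl-6-oxo-5-(prop-2-en-1-yl)decahydronaphthalene-1-carboxylate
Product: 19 methyl (1S,4aR,5S,8aS)-1,4a-dimethyl-6-methylidene-5-(prop-2-en-1-yl)decahydronaphthalene-1-carboxylate
Conditions: Zn, CH2Br2, TiCl4, THF/CH2Cl2, 0 °C → rt
Reagents that add atoms: dibromomethane (BrCBr)
Why: The same non-basic Zn/CH2Br2/TiCl4 methylenation converts the hindered C8 ketone into the C8=C17 methylene without epimerising the adjacent C9 centre.

Step 11
Reactants: 19 methyl (1S,4aR,5S,8aS)-1,4a-dimethyl-6-methylidene-5-(prop-2-en-1-yl)decahydronaphthalene-1-carboxylate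
Product: 21 methyl (1S,4aR,5S,8aS)-5-(3-hydroxypropyl)-1,4a-dimethyl-6-methylidenedecahydronaphthalene-1-carboxylate, via alkylborane 20 (not isolated)
Conditions: Sia2BH (from BH3·THF and 2-methylbut-2-ene), THF, 0 °C; then NaOH, H2O2, 0 °C → rt
Reagents that add atoms: hydrogen peroxide (OO)
Why: Hydroboration with the bulky dialkylborane is selective for the monosubstituted allyl alkene over the hindered 1,1-disubstituted exocyclic one and places boron on the terminal carbon C13, and oxidation with retention gives the primary alcohol.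

Step 12
Reactants: 21 methyl (1S,4aR,5S,8aS)-5-(3-hydroxypropyl)-1,4a-dimethyl-6-methylidenedecahydronaphthalene-1-carboxylate
Product: 22 methyl (1S,4aR,5S,8aS)-1,4a-dimethyl-6-methylidene-5-(3-oxopropyl)decahydronaphthalene-1-carboxylate
Conditions: Dess–Martin periodinane, NaHCO3, CH2Cl2, 0 °C → rt
Reagents that add atoms: none
Why: Dess–Martin oxidation takes the primary alcohol to the aldehyde under buffered, neutral conditions that leave the alkene and ester alone.

Step 13
Reactants: 22 methyl (1S,4aR,5S,8aS)-1,4a-dimethyl-6-methylidene-5-(3-oxopropyl)decahydronaphthalene-1-carboxylate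
Product: 23 methyl (1S,4aR,5S,8aS)-5-(but-3-yn-1-yl)-1,4a-dimethyl-6-methylidenedecahydronaphthalene-1-carboxylate
Conditions: dimethyl (1-diazo-2-oxopropyl)phosphonate, K2CO3, MeOH, 0 °C → rt
Reagents that add atoms: dimethyl (1-diazo-2-oxopropyl)phosphonate (COP(=O)(OC)C(=[N+]=[N-])C(C)=O)
Why: Ohira–Bestmann homologation (Seyferth–Gilbert type) converts the aldehyde into the terminal alkyne and adds C14, and K2CO3 in methanol leaves the hindered methyl ester unchanged.

Step 14
Reactants: 23 methyl (1S,4aR,5S,8aS)-5-(but-3-yn-1-yl)-1,4a-dimethyl-6-methylidenedecahydronaphthalene-1-carboxylate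
Product: 25 methyl (1S,4aR,5S,8aS)-5-[(3E)-5-hydroxy-3-methylpent-3-en-1-yl]-1,4a-dimethyl-6-methylidenedecahydronaphthalene-1-carboxylate, via alkenylalane 24 (not isolated)
Conditions: Me3Al, Cp2ZrCl2 (25 mol%), CH2Cl2, 0 °C → rt; then n-BuLi, THF/hexanes, −78 → 0 °C; (CH2O)n, rt; H2O work-up
Reagents that add atoms: trimethylaluminium (C[Al](C)C); formaldehyde, used as paraformaldehyde (C=O)
Why: Negishi zirconium-catalysed carboalumination adds methyl and aluminium syn across the terminal alkyne with methyl on the internal carbon C13, and the derived alanate is hydroxymethylated by formaldehyde with retention, so the trisubstituted alkene should form as the E isomer only, while the exocyclic alkene and the hindered ester are not expected to react.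

Step 15
Reactants: 25 methyl (1S,4aR,5S,8aS)-5-[(3E)-5-hydroxy-3-methylpent-3-en-1-yl]-1,4a-dimethyl-6-methylidenedecahydronaphthalene-1-carboxylate
Product: 26 methyl (1S,4aR,5S,8aS)-5-{2-[(2R,3R)-3-(hydroxymethyl)-2-methyloxiran-2-yl]ethyl}-1,4a-dimethyl-6-methylidenedecahydronaphthalene-1-carboxylate
Conditions: Ti(OiPr)4 (10 mol%), D-(−)-diethyl tartrate (12 mol%), t-BuOOH, 4 Å molecular sieves, CH2Cl2, −20 °C
Reagents that add atoms: tert-butyl hydroperoxide (CC(C)(C)OO)
Why: Sharpless asymmetric epoxidation of the E allylic alcohol with D-(−)-diethyl tartrate delivers oxygen to the face that gives the 13R,14R epoxy alcohol (reagent control, the same sense as for geraniol), and the alkoxide-directed titanium oxidant leaves the isolated exocyclic alkene untouched.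

Compound list
1 | 3-methylcyclohex-2-en-1-one | CC1=CC(=O)CCC1 | starting material
2 | ethynyltrimethylsilane | C#C[Si](C)(C)C | starting material
3 | bis(2-methylpropyl)aluminium enolate of (3S)-3-methyl-3-[1-(trimethylsilyl)ethenyl]cyclohexanone (C1=C2 enolate) | CC(C)C[Al](CC(C)C)OC1=C[C@@](C)(C(=C)[Si](C)(C)C)CCC1 | intermediate (not isolated)
4 | trimethyl({(3S)-3-methyl-3-[1-(trimethylsilyl)ethenyl]cyclohex-1-en-1-yl}oxy)silane | C[Si](C)(C)OC1=C[C@@](C)(C(=C)[Si](C)(C)C)CCC1 | intermediate
5 | methyl acrylate | C=CC(=O)OC | starting material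
6 | lithium (3S)-3-methyl-3-[1-(trimethylsilyl)ethenyl]cyclohex-1-en-1-olate | [Li]OC1=C[C@@](C)(C(=C)[Si](C)(C)C)CCC1 | intermediate (not isolated)
7 | methyl 3-{(1R,2S)-2-methyl-6-oxo-2-[1-(trimethylsilyl)ethenyl]cyclohexyl}propanoate (chain trans to the silylvinyl group) | O=C1CCC[C@](C)(C(=C)[Si](C)(C)C)[C@H]1CCC(=O)OC | intermediate
8 | methyl 3-[(1R,2R)-2-ethenyl-2-methyl-6-oxocyclohexyl]propanoate | O=C1CCC[C@](C)(C=C)[C@H]1CCC(=O)OC | intermediate
9 | methyl (1S,2R)-2-(3-methoxy-3-oxopropyl)-1-methyl-3-oxocyclohexane-1-carboxylate | O=C1CCC[C@](C)(C(=O)OC)[C@H]1CCC(=O)OC | intermediate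
10 | methyl (1S,2S)-2-(3-methoxy-3-oxopropyl)-1-methyl-3-methylidenecyclohexane-1-carboxylate | C=C1CCC[C@](C)(C(=O)OC)[C@H]1CCC(=O)OC | intermediate
11 | 3-[(1S,2S)-2-(methoxycarbonyl)-2-methyl-6-methylidenecyclohexyl]propanoic acid | C=C1CCC[C@](C)(C(=O)OC)[C@H]1CCC(=O)O | intermediate
12 | (trimethylsilyl)diazomethane | C[Si](C)(C)C=[N+]=[N-] | starting material
13 | mixed ethyl carbonic anhydride of acid 11 | C=C1CCC[C@](C)(C(=O)OC)[C@H]1CCC(=O)OC(=O)OCC | intermediate (not isolated)
14 | methyl (1S,2S)-2-(4-diazo-3-oxobutyl)-1-methyl-3-methylidenecyclohexane-1-carboxylate (ring A diazoketone, key-step precursor) | C=C1CCC[C@](C)(C(=O)OC)[C@H]1CCC(=O)C=[N+]=[N-] | intermediate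
15 | methyl (1R,3R,7S,8S)-8-methyl-4-oxotricyclo[5.4.0.0(1,3)]undecane-8-carboxylate (C8 ketone, C9–C10–C20 cyclopropane; H5, C20 and the ester on one face) | O=C1CC[C@H]2[C@@]3(CCC[C@]2(C)C(=O)OC)C[C@@H]13 | intermediate
16 | allyl bromide | C=CCBr | starting material
17 | lithium C8 enolate (C8=C9) of the ring-opened ketone, C20 methyl on C10 | [Li]OC1=C[C@@]2(C)CCC[C@](C)(C(=O)OC)[C@H]2CC1 | intermediate (not isolated)
18 | methyl (1S,4aS,5R,8aS)-1,4a-dimethyl-6-oxo-5-(prop-2-en-1-yl)decahydronaphthalene-1-carboxylate | O=C1CC[C@H]2[C@](C)(CCC[C@]2(C)C(=O)OC)[C@H]1CC=C | intermediate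
19 | methyl (1S,4aR,5S,8aS)-1,4a-dimethyl-6-methylidene-5-(prop-2-en-1-yl)decahydronaphthalene-1-carboxylate | C=C1CC[C@H]2[C@](C)(CCC[C@]2(C)C(=O)OC)[C@H]1CC=C | intermediate
20 | bis(3-methylbutan-2-yl)borane adduct of 19 (boron on C13) | C=C1CC[C@H]2[C@](C)(CCC[C@]2(C)C(=O)OC)[C@H]1CCCB(C(C)C(C)C)C(C)C(C)C | intermediate (not isolated)
21 | methyl (1S,4aR,5S,8aS)-5-(3-hydroxypropyl)-1,4a-dimethyl-6-methylidenedecahydronaphthalene-1-carboxylate | C=C1CC[C@H]2[C@](C)(CCC[C@]2(C)C(=O)OC)[C@H]1CCCO | intermediate
22 | methyl (1S,4aR,5S,8aS)-1,4a-dimethyl-6-methylidene-5-(3-oxopropyl)decahydronaphthalene-1-carboxylate | C=C1CC[C@H]2[C@](C)(CCC[C@]2(C)C(=O)OC)[C@H]1CCC=O | intermediate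
23 | methyl (1S,4aR,5S,8aS)-5-(but-3-yn-1-yl)-1,4a-dimethyl-6-methylidenedecahydronaphthalene-1-carboxylate | C=C1CC[C@H]2[C@](C)(CCC[C@]2(C)C(=O)OC)[C@H]1CCC#C | intermediate
24 | (E)-alkenyl(dimethyl)alane from 23 (aluminium on C14, methyl on C13) | C=C1CC[C@H]2[C@](C)(CCC[C@]2(C)C(=O)OC)[C@H]1CC/C(C)=C/[Al](C)C | intermediate (not isolated)
25 | methyl (1S,4aR,5S,8aS)-5-[(3E)-5-hydroxy-3-methylpent-3-en-1-yl]-1,4a-dimethyl-6-methylidenedecahydronaphthalene-1-carboxylate | C=C1CC[C@H]2[C@](C)(CCC[C@]2(C)C(=O)OC)[C@H]1CC/C(C)=C/CO | intermediate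
26 | methyl (1S,4aR,5S,8aS)-5-{2-[(2R,3R)-3-(hydroxymethyl)-2-methyloxiran-2-yl]ethyl}-1,4a-dimethyl-6-methylidenedecahydronaphthalene-1-carboxylate (CNP0175926.1) | C=C1CC[C@H]2[C@](C)(CCC[C@]2(C)C(=O)OC)[C@H]1CC[C@@]1(C)O[C@@H]1CO | target

Total step count: 15. Longest linear sequence: 15 steps (1 → 26).

Steps most likely to fail

Step 8. The carbenoid may add through the rotamer with an equatorial C5 side chain to the other alkene face (trans-fused tricycle), or be diverted into insertion at the tertiary allylic C5–H bond or into carbene dimerisation. The fallback sets out from 9 and comes back at 18; it closes ring B by an intramolecular Wittig reaction and brings in C20 by conjugate addition. Me3SnOH in 1,2-dichloroethane hydrolyses the chain ester of 9 without epimerising C5 and gives keto acid F1. Ethyl chloroformate and Et3N convert it into mixed anhydride F2, and 12 then gives keto diazoketone F3. Aqueous HBr in ether turns this into bromomethyl ketone F4, PPh3 gives phosphonium bromide F5, and aqueous Na2CO3 gives the stabilised ylide F6, which on heating in toluene condenses with the C10 ketone to give bicyclic enone F7 (C8 ketone, C9=C10). Me2CuLi adds to C10 of such an enone in the axial sense that leads to the cis-fused product, so C20 should enter cis to H5. The resulting C8 enolate is the same enolate as 17 and is allylated with 16 in THF/HMPA to give 18.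

Step 9. The dissolving metal may over-reduce the C4 ester, or proton transfer within the enolate before alkylation may lead to alkylation at C7 and to double alkylation. The fallback sets out from 15 and comes back at 18. The ring is opened with SmI2 in THF/DMPU at −78 °C, a single-electron reductant that tolerates esters, to give samarium enolate F8. This is acylated on oxygen with allyl chloroformate to give allyl enol carbonate F9, and Pd(PPh3)4 (zerovalent palladium) in THF then effects a decarboxylative Tsuji allylation that delivers the allyl group regiospecifically to C9 under neutral conditions, giving 18.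

Step 2. Anionic oligomerisation of the acrylate may outpace its capture by the hindered enolate, or a second Michael addition may follow proton transfer. The fallback sets out from 4 and comes back at 7. Enolate 6 is generated as before and alkylated with 16 in THF/DMPU, again anti to the silylvinyl group, to give allyl ketone F10. Excess 9-BBN hydroborates the allyl group and reduces the ketone (organoborane F11; the hindered vinylsilane is not touched), and NaOH/H2O2 gives diol F12. Jones oxidation (CrO3, H2SO4, acetone, 0 °C) gives keto acid F13, and 12 in toluene/MeOH esterifies it to 7.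

Further compounds
F1 | step 8 | 3-[(1R,2S)-2-(methoxycarbonyl)-2-methyl-6-oxocyclohexyl]propanoic acid | O=C1CCC[C@](C)(C(=O)OC)[C@H]1CCC(=O)O
F2 | step 8 | mixed ethyl carbonic anhydride of F1 | O=C1CCC[C@](C)(C(=O)OC)[C@H]1CCC(=O)OC(=O)OCC
F3 | step 8 | methyl (1S,2R)-2-(4-diazo-3-oxobutyl)-1-methyl-3-oxocyclohexane-1-carboxylate | O=C1CCC[C@](C)(C(=O)OC)[C@H]1CCC(=O)C=[N+]=[N-]
F4 | step 8 | methyl (1S,2R)-2-(4-bromo-3-oxobutyl)-1-methyl-3-oxocyclohexane-1-carboxylate | O=C1CCC[C@](C)(C(=O)OC)[C@H]1CCC(=O)CBr
F5 | step 8 | {4-[(1R,2S)-2-(methoxycarbonyl)-2-methyl-6-oxocyclohexyl]-2-oxobutyl}triphenylphosphonium bromide | O=C1CCC[C@](C)(C(=O)OC)[C@H]1CCC(=O)C[P+](c2ccccc2)(c3ccccc3)c4ccccc4.[Br-]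
F6 | step 8 | methyl (1S,2R)-1-methyl-3-oxo-2-[3-oxo-4-(triphenyl-λ5-phosphanylidene)butyl]cyclohexane-1-carboxylate | O=C1CCC[C@](C)(C(=O)OC)[C@H]1CCC(=O)C=P(c2ccccc2)(c3ccccc3)c4ccccc4
F7 | step 8 | methyl (1S,8aS)-1-methyl-6-oxo-1,2,3,4,6,7,8,8a-octahydronaphthalene-1-carboxylate | O=C1CC[C@H]2C(=C1)CCC[C@]2(C)C(=O)OC
F8 | step 9 | diiodosamarium C8 enolate of the ring-opened ketone | I[Sm](I)OC1=C[C@@]2(C)CCC[C@](C)(C(=O)OC)[C@H]2CC1
F9 | step 9 | methyl (1S,4aS,8aS)-1,4a-dimethyl-6-{[(prop-2-en-1-yloxy)carbonyl]oxy}-1,2,3,4,4a,7,8,8a-octahydronaphthalene-1-carboxylate | C=CCOC(=O)OC1=C[C@@]2(C)CCC[C@](C)(C(=O)OC)[C@H]2CC1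
F10 | step 2 | (2R,3S)-3-methyl-2-(prop-2-en-1-yl)-3-[1-(trimethylsilyl)ethenyl]cyclohexan-1-one | O=C1CCC[C@](C)(C(=C)[Si](C)(C)C)[C@H]1CC=C
F11 | step 2 | bis(9-borabicyclo[3.3.1]nonan-9-yl) adduct of F10 (borinate on the former carbonyl oxygen, boron on the chain terminus; carbinol epimers) | C1(OB2C3CCCC2CCC3)CCC[C@](C)(C(=C)[Si](C)(C)C)[C@H]1CCCB4C5CCCC4CCC5
F12 | step 2 | 3-{(1R,2S)-6-hydroxy-2-methyl-2-[1-(trimethylsilyl)ethenyl]cyclohexyl}propan-1-ol (carbinol epimers) | OC1CCC[C@](C)(C(=C)[Si](C)(C)C)[C@H]1CCCO
F13 | step 2 | 3-{(1R,2S)-2-methyl-6-oxo-2-[1-(trimethylsilyl)ethenyl]cyclohexyl}propanoic acid | O=C1CCC[C@](C)(C(=C)[Si](C)(C)C)[C@H]1CCC(=O)O
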